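**Retrosynthetic overview**
- The only skeletal disconnection is the aryl–alkyl bond C6–C1′ of the target. It is cut to a 6-iodo-isoflavone and a C5 diol whose stereocentre already has the target's (R) configuration.
- C5 piece: D-mannitol-derived glycerate ester 1 → dimethyl carbinol 2 → isopropenyl acetonide 3 → diol 4 (stereocentre bought, never touched).
- Aryl piece: genistein 5 → 7,4′-bis-silyl ether 6 → 6-iodide 7 (iodination directed by the free 5-OH).
- Union: 4 + 7 under visible light with iridium/nickel catalysis, via acetal 8 to coupled ether 9, desilylated in the same pot to target 10.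
- Rings: none is built. Rings A, B and C arrive in genistein; the dioxolane of 1 is only a protecting ring, opened in step 3.

Assumption: methyl (R)-2,2-dimethyl-1,3-dioxolane-4-carboxylate (made from D-mannitol) and genistein count as commercial starting materials; the target stereocentre (C2′ of the side chain) is (R) as drawn.

**Step 1**
Reactants: 1 methyl (4R)-2,2-dimethyl-1,3-dioxolane-4-carboxylate
Product: 2 2-[(4R)-2,2-dimethyl-1,3-dioxolan-4-yl]propan-2-ol
Conditions: MeMgBr (2.5 equiv), THF, 0 °C to 23 °C; aq. NH4Cl
Reagents that add atoms: methylmagnesium bromide, C[Mg]Br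
Why: Double Grignard addition to the ester gives the tertiary carbinol; addition outpaces enolisation, so the bought dioxolane stereocentre is kept.

**Step 2**
Reactants: 2 2-[(4R)-2,2-dimethyl-1,3-dioxolan-4-yl]propan-2-ol
Product: 3 (4S)-2,2-dimethyl-4-(prop-1-en-2-yl)-1,3-dioxolane
Conditions: SOCl2 (1.5 equiv), pyridine, CH2Cl2, −10 °C to 0 °C; careful concentration (volatile product)
Reagents that add atoms: none
Why: Tertiary-alcohol dehydration by pyridine-mediated E2 elimination of the chlorosulfite takes one of six accessible methyl hydrogens rather than the single hindered ring C–H, giving the isopropenyl group; the stereocentre is not involved (the descriptor changes to S only through CIP priorities).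

**Step 3**
Reactants: 3 (4S)-2,2-dimethyl-4-(prop-1-en-2-yl)-1,3-dioxolane
Product: 4 (2S)-3-methylbut-3-ene-1,2-diol
Conditions: Dowex 50WX8 (H+ form), THF/H2O 4:1, 40 °C; filter, concentrate
Reagents that add atoms: none
Why: Acid-catalysed acetal hydrolysis under mild resin acid frees the diol without hydrating the 1,1-disubstituted alkene or ionising the allylic C–O bond; the stereocentre is untouched.

**Step 4**
Reactants: 5 genistein (5,7-dihydroxy-3-(4-hydroxyphenyl)-4H-chromen-4-one)
Product: 6 7-[(tert-butyldimethylsilyl)oxy]-3-{4-[(tert-butyldimethylsilyl)oxy]phenyl}-5-hydroxy-4H-chromen-4-one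
Conditions: TBSCl (2.2 equiv), imidazole, DMF, 0 °C to 23 °C
Reagents that add atoms: tert-butyldimethylsilyl chloride, CC(C)(C)[Si](C)(C)Cl
Why: Chemoselective phenol silylation: the 5-OH is hydrogen-bonded to the C4 carbonyl and stays free, while the 7- and 4′-OH react.

**Step 5**
Reactants: 6 7-[(tert-butyldimethylsilyl)oxy]-3-{4-[(tert-butyldimethylsilyl)oxy]phenyl}-5-hydroxy-4H-chromen-4-one
Product: 7 7-[(tert-butyldimethylsilyl)oxy]-3-{4-[(tert-butyldimethylsilyl)oxy]phenyl}-5-hydroxy-6-iodo-4H-chromen-4-one
Conditions: BnMe3N+ ICl2− (1.05 equiv), CaCO3, CH2Cl2/MeOH 5:2, 23 °C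
Reagents that add atoms: benzyltrimethylammonium dichloroiodate, C[N+](C)(C)Cc1ccccc1.Cl[I-]Cl
Why: Electrophilic aromatic iodination directed by the free 5-OH to its only open ortho position, C6, the selectivity pattern of 5-hydroxy-7-alkoxy chromones (5,7-dialkoxy systems go to C8).

**Step 6**
Reactants: 4 (2S)-3-methylbut-3-ene-1,2-diol; 7 7-[(tert-butyldimethylsilyl)oxy]-3-{4-[(tert-butyldimethylsilyl)oxy]phenyl}-5-hydroxy-6-iodo-4H-chromen-4-one
Product: 10 5,7-dihydroxy-6-[(2R)-2-hydroxy-3-methylbut-3-en-1-yl]-3-(4-hydroxyphenyl)-4H-chromen-4-one, via benzoxazoline adduct 8 (not isolated), via bis-silyl coupled ether 9 (not isolated)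
Conditions: 4 (1.8 equiv), 5,7-di-tert-butyl-3-phenylbenzoxazolium BF4 (1.6 equiv), pyridine, MTBE, 23 °C, 15 min; then 7 (1.0 equiv), [Ir(ppy)2(dtbbpy)]PF6 (2 mol%), NiBr2(dtbbpy) (10 mol%), quinuclidine, MTBE/DMA 1:1, 450 nm LEDs, 25 °C; then KHF2, MeOH, 23 °C, same pot (ppy = 2-phenylpyridinato, dtbbpy = 4,4′-di-tert-butyl-2,2′-bipyridine)
Reagents that add atoms: none
Why: Proposed new method: primary-selective deoxygenative arylation of an unprotected, enantiopure allylic 1,2-diol with a di-ortho-oxygenated hydroxy-iodochromone, not demonstrated for either substrate type; the bulky benzoxazolium condenses reversibly and preferentially with the primary hydroxyl to give N,O-acetal 8, the excited iridium photocatalyst oxidises its N-aryl aminal, quinuclidine removes the aminal proton, and β-scission of the resulting carbon radical releases the primary radical •CH2–CH(OH)–C(CH3)=CH2 while the hydroxyl oxygen leaves as the benzoxazolone C=O; zerovalent nickel inserts into the C6–I bond of 7, the aryl nickel halide captures the radical and reductive elimination from trivalent nickel forms the C6–C1′ bond of 9, after which KHF2 cleaves both aryl silyl ethers; the stereocentre is the one bought in 1 and is never a radical or ionic site, the methyl group on the alkene should slow the 3-exo closure that leads to a 1,2-vinyl shift (estimated 10^2–10^3 s−1) below nickel capture (estimated about 10^4 s−1 at 10 mol% nickel), and this weakly oxidising photocatalyst should not convert quinuclidine into a hydrogen-abstracting radical cation that could attack the allylic carbinol C–H; closest known reaction type: benzoxazolium (NHC)-mediated deoxygenative arylation of simple alcohols with aryl bromides under iridium/nickel metallaphotoredox catalysis, followed by standard fluoride cleavage of aryl silyl ethers.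

**Compound list**
1 | methyl (4R)-2,2-dimethyl-1,3-dioxolane-4-carboxylate | COC(=O)[C@H]1COC(C)(C)O1 | starting material
2 | 2-[(4R)-2,2-dimethyl-1,3-dioxolan-4-yl]propan-2-ol | CC(C)(O)[C@H]1COC(C)(C)O1 | intermediate
3 | (4S)-2,2-dimethyl-4-(prop-1-en-2-yl)-1,3-dioxolane | C=C(C)[C@H]1COC(C)(C)O1 | intermediate
4 | (2S)-3-methylbut-3-ene-1,2-diol | C=C(C)[C@H](O)CO | intermediate
5 | genistein, 5,7-dihydroxy-3-(4-hydroxyphenyl)-4H-chromen-4-one | O=c1c(-c2ccc(O)cc2)coc2cc(O)cc(O)c12 | starting material
6 | 7-[(tert-butyldimethylsilyl)oxy]-3-{4-[(tert-butyldimethylsilyl)oxy]phenyl}-5-hydroxy-4H-chromen-4-one | CC(C)(C)[Si](C)(C)Oc1ccc(cc1)-c1coc2cc(O[Si](C)(C)C(C)(C)C)cc(O)c2c1=O | intermediate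
7 | 7-[(tert-butyldimethylsilyl)oxy]-3-{4-[(tert-butyldimethylsilyl)oxy]phenyl}-5-hydroxy-6-iodo-4H-chromen-4-one | CC(C)(C)[Si](C)(C)Oc1ccc(cc1)-c1coc2cc(O[Si](C)(C)C(C)(C)C)c(I)c(O)c2c1=O | intermediate
8 | (2S)-1-[(5,7-di-tert-butyl-3-phenyl-2,3-dihydro-1,3-benzoxazol-2-yl)oxy]-3-methylbut-3-en-2-ol (both epimers at the acetal carbon) | C=C(C)[C@H](O)COC1Oc2c(C(C)(C)C)cc(C(C)(C)C)cc2N1c1ccccc1 | intermediate
9 | 7-[(tert-butyldimethylsilyl)oxy]-3-{4-[(tert-butyldimethylsilyl)oxy]phenyl}-5-hydroxy-6-[(2R)-2-hydroxy-3-methylbut-3-en-1-yl]-4H-chromen-4-one | C=C(C)[C@H](O)Cc1c(O[Si](C)(C)C(C)(C)C)cc2occ(-c3ccc(O[Si](C)(C)C(C)(C)C)cc3)c(=O)c2c1O | intermediate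
10 | 5,7-dihydroxy-6-[(2R)-2-hydroxy-3-methylbut-3-en-1-yl]-3-(4-hydroxyphenyl)-4H-chromen-4-one | C=C(C)[C@H](O)Cc1c(O)cc2occ(-c3ccc(O)cc3)c(=O)c2c1O | target

**Step count and risks**
Total step count: 6. Longest linear sequence: 4 steps (1 → 2 → 3 → 4 → 10; steps 1, 2, 3 and 6).

Most likely to fail, in this order:

1. **Step 6 (the proposed new coupling).** Possible failures:
   - the secondary hydroxyl engages the benzoxazolium (mixed adducts or a cyclic ortho-amide), which would release the allylic secondary radical;
   - slow radical capture at the di-ortho-substituted aryl nickel, giving protodeiodination back to 6, the 1,2-vinyl shift, or β-hydride loss to a methyl ketone;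
   - quenching of the photocatalyst by the 5-phenoxide.

   Fallback with known chemistry, setting out from 4: primary-selective Appel bromination (CBr4, PPh3, CH2Cl2, 0 °C) gives (2S)-1-bromo-3-methylbut-3-en-2-ol F1. F1 is joined to iodide 7 by the established silyl-radical-mediated nickel/photoredox cross-electrophile coupling of aryl halides with alkyl bromides ([Ir{dF(CF3)ppy}2(dtbbpy)]PF6, NiCl2(dtbbpy), (Me3Si)3SiH, 2,6-lutidine, DME, blue LEDs). This comes back to the route at 9, which is desilylated with KHF2/MeOH as in step 6.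

2. **Step 2 (dehydration).** Possible failures: loss of the ring C–H to give the exocyclic enol ether, tertiary chloride formation, or loss of the volatile product. Fallback setting out from 1: MeNH(OMe)·HCl and iPrMgCl (THF, −20 °C) give the Weinreb amide (4R)-N-methoxy-N,2,2-trimethyl-1,3-dioxolane-4-carboxamide F2. MeMgBr (THF, 0 °C) then gives the methyl ketone 1-[(4R)-2,2-dimethyl-1,3-dioxolan-4-yl]ethan-1-one F3. Wittig methylenation (Ph3P=CH2 from Ph3PCH3Br and KN(SiMe3)2, THF, −78 °C to 0 °C) fixes the alkene position unambiguously and comes back to the route at 3. The enantiomeric purity of F3 and 3 must be checked, since F3 can enolise.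

3. **Step 5 (iodination).** Possible failures: competing C8 or 6,8-di-iodination, or partial loss of silyl groups in methanol. Fallback setting out from 6: amine-delivered ortho-bromination (tert-butylamine/Br2 complex, toluene, −70 °C), in which the hydrogen-bonded phenol directs bromine to its only free ortho carbon, gives 6-bromo-7-[(tert-butyldimethylsilyl)oxy]-3-{4-[(tert-butyldimethylsilyl)oxy]phenyl}-5-hydroxy-4H-chromen-4-one F4. F4 takes the place of 7 in step 6 (aryl bromides are the usual electrophiles of that coupling type) and comes back to the route at 9.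

**Further compounds**
F1 | step 6 | (2S)-1-bromo-3-methylbut-3-en-2-ol | C=C(C)[C@H](O)CBr
F2 | step 2 | (4R)-N-methoxy-N,2,2-trimethyl-1,3-dioxolane-4-carboxamide | CON(C)C(=O)[C@H]1COC(C)(C)O1
F3 | step 2 | 1-[(4R)-2,2-dimethyl-1,3-dioxolan-4-yl]ethan-1-one | CC(=O)[C@H]1COC(C)(C)O1
F4 | step 5 | 6-bromo-7-[(tert-butyldimethylsilyl)oxy]-3-{4-[(tert-butyldimethylsilyl)oxy]phenyl}-5-hydroxy-4H-chromen-4-one | CC(C)(C)[Si](C)(C)Oc1ccc(cc1)-c1coc2cc(O[Si](C)(C)C(C)(C)C)c(Br)c(O)c2c1=O
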